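Start from the small charge of reagent, 0.100 M in this flask and 0.10 M in the autumn run, and take one substrate per reagent as the working assumption. The autumn run is the nearest thing to this flask: it has the same reagent charge, but 0.30 M of substrate where the flask has 0.20 M.

- autumn: substrate 0.30 M; reagent 0.10 M; run made earlier
- flask: substrate 0.20 M; reagent 0.100 M; time 50 min

autumn run (percent of the substrate charged)

| time / min | target / % | isomer of the product / % | substrate / % |
|---|---|---|---|
| 0.417 | 0.6 | 0.5 | 79.4 |
| 1.33 | 2.8 | 1.7 | 69.2 |
| 2.50 | 5.8 | 2.6 | 67.0 |
| 4.00 | 8.1 | 4.8 | 66.0 |
| 5.00 | 8.4 | 4.9 | 66.2 |

(readings scatter by 0.3 percentage points)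

* share of target in target plus isomer of the product at 40 s
* share of target in target plus isomer of the product at 6.0 min
* share of target in target plus isomer of the product at 50 min
* which of target and isomer of the product there is more of at 50 min

In both flasks the reagent is the limiting reagent, because its charge is smaller than the substrate's. Subtract one from the other: the flask keeps 0.100 M and the autumn run 0.200 M. Call this the free substrate, what stands over once each reagent has taken one substrate.

Test it on the autumn run. The reading of 66.2 % at 5.00 min is 0.199 M of substrate, close to the free substrate, and the fall has nearly stopped by then. So the two flasks should stop in different places: the autumn run near 66.7 % of its charge, this flask near 50.0 % of its charge.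

Now take the products. The last autumn reading puts target at 63.2 % of target plus isomer, and I carry that reading to all three asked times.

The forecast gives 62 %, 63 % and 62 %, with target ahead, and adds “so the 50 min range is wide and skewed low”.

The flask gives 64.6 %, 64.2 % and 61.6 %, with target ahead, 15.1 % against 9.39 %, so the forecast held.

    substrate + reagent → intermediate + released group (k = 0.140 /M/s)
    intermediate ⇌ target (K = 5.00, k = 0.00170 /s)
    intermediate ⇌ isomer of the product (K = 2.00, k = 9.30 × 10⁻⁴ /s)
    intermediate → side product A (k = 4.70 × 10⁻⁴ /s)
    crystals ⇌ released group, rate k5*(cs5 - [released group]) while solid is left; crystals form when [released group] > cs5 (solubility = 0.180 M, k = 0.0250 /s)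
    substrate + target → side product B (k = 0.00230 /M/s)

In this flask, substrate stood at 49.9 % after 5.00 min, then sank to 39.5 % at 50.0 min, while side product B reached 20.9 %. Reckoned with the free substrate, the half-life of target in the step to side product B is 50.2 min in this flask. The neighbour flask with 0.34 M of substrate has 0.240 M of free substrate, more than this flask, so the same half-life there is shorter, 20.9 min. That neighbour flask ends with target at 4.93 % and isomer of the product at 5.03 %, a share of 49.5 %.

(The readings stem from a simulated flask on assumed constants, and the scatter is random.)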